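(All runs were computed for an exercise; the scatter is artificial.)

If the Tuesday's flask is to end above the share of its J that Sunday's flask reached, then Sunday's levelling must be something that more L lifts: the two flasks hold the same J, and the Tuesday's flask holds 2.29 times the L.

| flask | J | L | time |
|---|---|---|---|
| Saturday's | 0.150 M | 0.0120 M |  |
| Friday's | 0.300 M | 0.0120 M |  |
| Sunday's | 0.150 M | 0.0240 M |  |
| Tuesday's | 0.150 M | 0.0550 M | 8.7 min |

| run | time / min | [G] / M |
|---|---|---|
| Saturday's run | 0.49 | 0.0012 |
| Saturday's run | 1.5 | 0.0079 |
| Saturday's run | 2.9 | 0.0258 |
| Saturday's run | 4.5 | 0.0427 |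
| Saturday's run | 6.5 | 0.0569 |
| Saturday's run | 8.7 | 0.0633 |
| Friday's run | 0.49 | 0.0014 |
| Friday's run | 1.5 | 0.0121 |
| Friday's run | 2.9 | 0.0336 |
| Friday's run | 4.5 | 0.0569 |
| Friday's run | 6.5 | 0.0831 |
| Friday's run | 8.7 | 0.0999 |
| Sunday's run | 0.49 | 0.0024 |
| Sunday's run | 1.5 | 0.0182 |
| Sunday's run | 2.9 | 0.0463 |
| Sunday's run | 4.5 | 0.0643 |
| Sunday's run | 6.5 | 0.0715 |
| Sunday's run | 8.7 | 0.0714 |

(each reading ± 0.001 M)

- Overall: J -> G, with L as catalyst.
- Constant volume, constant temperature.
- What is held in complexes is read along with the free species.
- An order is taken over about fifteen percent of the charge, up and down.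

1. how the opening rate goes with [J] round the charge of the Saturday's run: the exponent of the rate at two percent of J gone to G (one fixed amount of G, the same in the runs compared)
2. how the opening rate goes with [L] round the charge of the Saturday's run: the exponent of the rate at two percent of J gone to G
3. G in the Tuesday's run at 8.7 min, as a share of the J charged

1. Sunday's run ends with 47.6% of its J charge as G; this fraction of the J charged, at Sunday's last reading, is the ceiling share.

2. With 2.00 times the L, Sunday's G stands at 2.30 times Saturday's at 1.5 min, but at 1.13 times at 8.7 min. In these two runs the lead shrinks, and Saturday's G is still rising at its last reading.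

3. Over Sunday's last three intervals, G changes by 12 percentage points, then 4.8 points, then −0.067 points of the charge. Taking these unequal intervals as alike, a smooth slowing would repeat the factor 0.400 and add 1.9 points in the last interval. The reading falls short of that, though one share carries a scatter of 0.67 points. This is a weak hint that G is being lost near the top.

4. The opposite outcome therefore finds no support in Sunday's readings. My own rough reckoning takes one such shortfall from the ceiling share and puts the Tuesday's flask at 45.6%.

5. The forecast gave 0.37 for the order in J, 0.67 for the order in L and 47.7% for the Tuesday's share, higher than my 45.6%, on the ground that the levelling “suggests equilibrium rather than catalyst death”.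

6. The flask gives 0.25 for the order in J, 0.59 for the order in L and 43.3% for the Tuesday's share, 4.3 points under the ceiling share.

    Ek + J ⇌ LJ, settled at all times (11.00 M⁻¹)
    LJ ⇌ G + Ek (2.562 min⁻¹, 14.16 M⁻¹ min⁻¹)
    L → Ek (0.6540 min⁻¹)
    G → Qa (0.06900 min⁻¹)

The Tuesday's flask stands under the ceiling share because G passes into Qa: the Tuesday's run without that step gives 58.6% against 43.3% at 8.7 min, and that 58.6% lies 11 points above the ceiling share. The slow passing of L into Ek is not the reason, since the Tuesday's run without that slowness gives 41.8%, also under the ceiling share. By 8.7 min the step into Qa lowers the Tuesday's G by 15 points of the J charged.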